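**Retrosynthetic overview**
1. Target 17 comes from 16 by one global hydrogenolysis (two benzyl ethers and the 5,6-diphenylmethylene ketal).
2. Ring C is the only ring built and is formed last: C4–C3 and O1–C2 are made together by a proposed Rh(III)-catalysed oxidative [4+2] annulation of salicylaldehyde 7 (ring A) with aryl methyl ynol ether 15 (ring B, C2, C3 and the 3-OMe).
3. 7 comes from ortho-formylation of phenol 5, which comes from catechol ketalisation of the triol obtained by Thiele–Winter acetoxylation of 2,3-dimethoxy-1,4-benzoquinone, itself from 2,3-dimethoxyphenol.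
4. 15 comes from enol triflate elimination of the α-methoxy ketone 12, made via the Weinreb amide from methyl 3,5-dihydroxy-4-methoxybenzoate.
5. Ring order: rings A and B are bought as arenes, a temporary dioxole ring is put on ring A in step 3, ring C is closed in step 10.

Assumption: the target has no stereocentre or other stereogenic element, so "single enantiomer" is met trivially; the only stereo-defined species are the (Z)-enolate 13 and (Z)-enol triflate 14.

**Route**

Step 1
Reactants: 1 2,3-dimethoxyphenol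
Product: 2 2,3-dimethoxy-1,4-benzoquinone
Conditions: Fremy's salt (2.5 equiv), KH2PO4, H2O/acetone, 0 °C to rt
Reagents that add atoms: potassium nitrosodisulfonate (Fremy's salt), [K+].[K+].[O]N(S(=O)(=O)[O-])S(=O)(=O)[O-]
Why: Teuber oxidation of a phenol with a free para position gives the p-quinone, and C4 is the only para position.

Step 2
Reactants: 2 2,3-dimethoxy-1,4-benzoquinone
Product: 3 5,6-dimethoxybenzene-1,2,4-triyl triacetate
Conditions: Ac2O, H2SO4 (cat.), rt, 24–48 h
Reagents that add atoms: acetic anhydride, CC(=O)OC(C)=O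
Why: Thiele–Winter acetoxylation adds acetate to the unsubstituted enone side of the symmetric quinone, so a single triacetate with five contiguous oxygens forms.

Step 3
Reactants: 3 5,6-dimethoxybenzene-1,2,4-triyl triacetate
Product: 5 6,7-dimethoxy-2,2-diphenyl-1,3-benzodioxol-5-ol, via free triol 4 (not isolated)
Conditions: HCl (cat., 1.25 M in MeOH), degassed MeOH, 50 °C, Ar; evaporate; then Ph2CCl2 (1.1 equiv), Ph2O, 170 °C, Ar
Reagents that add atoms: dichlorodiphenylmethane, ClC(Cl)(c1ccccc1)c1ccccc1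
Why: Acid-catalysed transesterification frees the triol, and catechol ketalisation with Ph2CCl2 can only bridge the single vicinal diol, leaving the isolated hydroxyl free; telescoping avoids air oxidation of the hydroxyhydroquinone.

Step 4
Reactants: 5 6,7-dimethoxy-2,2-diphenyl-1,3-benzodioxol-5-ol
Product: 7 5-hydroxy-6,7-dimethoxy-2,2-diphenyl-1,3-benzodioxole-4-carbaldehyde, via hydroxymethyl phenol 6 (not isolated)
Conditions: MgCl2 (2 equiv), Et3N (4 equiv), (CH2O)n (6 equiv), MeCN, reflux; aq. citric acid work-up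
Reagents that add atoms: formaldehyde (as paraformaldehyde), C=O
Why: Casnati–Skattebøl ortho-formylation sends formaldehyde through the magnesium phenoxide to the only free ring position, and a second formaldehyde oxidises the hydroxymethyl phenol by Oppenauer-type hydride transfer.

Step 5
Reactants: 8 methyl 3,5-dihydroxy-4-methoxybenzoate
Product: 9 methyl 3,5-bis(benzyloxy)-4-methoxybenzoate
Conditions: BnBr (2.4 equiv), K2CO3 (3 equiv), DMF, 60 °C
Reagents that add atoms: benzyl bromide, BrCc1ccccc1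
Why: Williamson ether synthesis on two equivalent phenols.

Step 6
Reactants: 9 methyl 3,5-bis(benzyloxy)-4-methoxybenzoate
Product: 10 3,5-bis(benzyloxy)-N,4-dimethoxy-N-methylbenzamide
Conditions: MeNH(OMe)·HCl (1.5 equiv), i-PrMgCl (3.0 equiv), THF, −20 to 0 °C
Reagents that add atoms: N,O-dimethylhydroxylamine hydrochloride, CNOC.Cl
Why: Direct ester-to-Weinreb-amide aminolysis by the magnesium amide generated in the flask.

Step 7
Reactants: 10 3,5-bis(benzyloxy)-N,4-dimethoxy-N-methylbenzamide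
Product: 12 1-[3,5-bis(benzyloxy)-4-methoxyphenyl]-2-methoxyethan-1-one, via tetrahedral lithium adduct 11 (not isolated)
Conditions: Bu3SnCH2OMe (1.5 equiv), n-BuLi (1.4 equiv), THF, −78 °C; then 10, −78 °C; aq. NH4Cl
Reagents that add atoms: tributyl(methoxymethyl)stannane, CCCC[Sn](CCCC)(CCCC)COC; n-butyllithium, [Li]CCCC (its lithium stays only in adduct 11)
Why: Weinreb ketone synthesis with an α-alkoxy organolithium from tin–lithium exchange; the chelated adduct prevents over-addition.

Step 8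
Reactants: 12 1-[3,5-bis(benzyloxy)-4-methoxyphenyl]-2-methoxyethan-1-one
Product: 14 (Z)-1-[3,5-bis(benzyloxy)-4-methoxyphenyl]-2-methoxyethenyl trifluoromethanesulfonate, via lithium enolate 13 (not isolated)
Conditions: LiHMDS (1.2 equiv), THF, −78 °C; PhNTf2 (1.2 equiv), −78 to 0 °C; aq. NH4Cl
Reagents that add atoms: N-phenylbis(trifluoromethanesulfonimide), O=S(=O)(N(c1ccccc1)S(=O)(=O)C(F)(F)F)C(F)(F)F; lithium hexamethyldisilazide, [Li]N([Si](C)(C)C)[Si](C)(C)C (its lithium stays only in enolate 13)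
Why: Chelation-controlled enolisation of the α-alkoxy ketone gives the (Z)-enolate, and enolate O-triflation with PhNTf2 keeps that geometry.

Step 9
Reactants: 14 (Z)-1-[3,5-bis(benzyloxy)-4-methoxyphenyl]-2-methoxyethenyl trifluoromethanesulfonate
Product: 15 1,3-bis(benzyloxy)-2-methoxy-5-(methoxyethynyl)benzene
Conditions: KOt-Bu (2 equiv), THF, −78 to −40 °C; cold filtration through Et3N-deactivated silica, used promptly
Reagents that add atoms: none
Why: Anti E2 elimination of triflic acid from the enol triflate (H and OTf are anti in the Z isomer) is an established route from α-alkoxy ketones to ynol ethers.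

Step 10
Reactants: 7 5-hydroxy-6,7-dimethoxy-2,2-diphenyl-1,3-benzodioxole-4-carbaldehyde; 15 1,3-bis(benzyloxy)-2-methoxy-5-(methoxyethynyl)benzene
Product: 16 2-[3,5-bis(benzyloxy)-4-methoxyphenyl]-3,7,8-trimethoxy-5,6-[(diphenylmethylene)dioxy]-4H-chromen-4-one
Conditions: [Cp*RhCl2]2 (2.5 mol%), Cu(OAc)2 (2.2 equiv), Na2CO3 (1.1 equiv), 4 Å MS, DCE, 70 °C, Ar; 15 (1.5 equiv) added over 4 h
Reagents that add atoms: none
Why: Proposed new method: phenoxide-directed formyl C–H activation of 7 by Cp*Rh(III) acetate (concerted metalation–deprotonation) gives a five-membered acyl rhodacycle, the polarised ynol ether inserts into the Rh–acyl bond with the acyl carbon going to the electrophilic oxygen-bearing alkyne carbon and Rh to the aryl-bearing carbon (ynol ether polarisation and the usual Cp*Rh preference for the aryl-substituted carbon point the same way), C–O reductive elimination from the seven-membered rhodacycle closes the pyranone as the 2-aryl-3-methoxy isomer, and Cu(II) reoxidises Rh(I); the methyl ynol ether has no β-hydrogen for retro-ene loss of ketene, and carbonate buffering with slow addition limits its acetolysis; the closest known reaction type is the Rh-catalysed oxidative annulation of salicylaldehydes with diaryl or alkyl aryl alkynes to chromones, together with Rh(III) C–H annulations of ynamides, neither shown with an ynol ether.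

Step 11
Reactants: 16 2-[3,5-bis(benzyloxy)-4-methoxyphenyl]-3,7,8-trimethoxy-5,6-[(diphenylmethylene)dioxy]-4H-chromen-4-one
Product: 17 5,6,3',5'-tetrahydroxy-3,7,8,4'-tetramethoxyflavone
Conditions: H2 (1 atm), 10% Pd/C, THF/MeOH, rt
Reagents that add atoms: none
Why: Pd-catalysed hydrogenolysis cleaves both benzyl ethers and the benzhydrylidene ketal while methyl ethers and the tetrasubstituted flavone C2=C3 bond stay intact; the product is achiral.

**Compound list**
1 | 2,3-dimethoxyphenol | COc1cccc(O)c1OC | starting material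
2 | 2,3-dimethoxy-1,4-benzoquinone | COC1=C(OC)C(=O)C=CC1=O | intermediate
3 | 5,6-dimethoxybenzene-1,2,4-triyl triacetate | COc1c(OC)c(OC(C)=O)cc(OC(C)=O)c1OC(C)=O | intermediate
4 | 5,6-dimethoxybenzene-1,2,4-triol (free triol, not isolated) | COc1c(OC)c(O)cc(O)c1O | intermediate
5 | 6,7-dimethoxy-2,2-diphenyl-1,3-benzodioxol-5-ol | COc1c(OC)c(O)cc2OC(c3ccccc3)(c3ccccc3)Oc12 | intermediate
6 | 4-(hydroxymethyl)-6,7-dimethoxy-2,2-diphenyl-1,3-benzodioxol-5-ol (hydroxymethyl phenol, not isolated) | COc1c(OC)c(O)c(CO)c2OC(c3ccccc3)(c3ccccc3)Oc12 | intermediate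
7 | 5-hydroxy-6,7-dimethoxy-2,2-diphenyl-1,3-benzodioxole-4-carbaldehyde | COc1c(OC)c(O)c(C=O)c2OC(c3ccccc3)(c3ccccc3)Oc12 | intermediate
8 | methyl 3,5-dihydroxy-4-methoxybenzoate | COC(=O)c1cc(O)c(OC)c(O)c1 | starting material
9 | methyl 3,5-bis(benzyloxy)-4-methoxybenzoate | COC(=O)c1cc(OCc2ccccc2)c(OC)c(OCc2ccccc2)c1 | intermediate
10 | 3,5-bis(benzyloxy)-N,4-dimethoxy-N-methylbenzamide | CON(C)C(=O)c1cc(OCc2ccccc2)c(OC)c(OCc2ccccc2)c1 | intermediate
11 | lithium 1-[3,5-bis(benzyloxy)-4-methoxyphenyl]-2-methoxy-1-[methoxy(methyl)amino]ethan-1-olate (tetrahedral lithium adduct, racemic, not isolated) | [Li]OC(COC)(N(C)OC)c1cc(OCc2ccccc2)c(OC)c(OCc2ccccc2)c1 | intermediate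
12 | 1-[3,5-bis(benzyloxy)-4-methoxyphenyl]-2-methoxyethan-1-one | COCC(=O)c1cc(OCc2ccccc2)c(OC)c(OCc2ccccc2)c1 | intermediate
13 | lithium (Z)-1-[3,5-bis(benzyloxy)-4-methoxyphenyl]-2-methoxyethen-1-olate (lithium enolate, not isolated) | CO/C=C(\O[Li])c1cc(OCc2ccccc2)c(OC)c(OCc2ccccc2)c1 | intermediate
14 | (Z)-1-[3,5-bis(benzyloxy)-4-methoxyphenyl]-2-methoxyethenyl trifluoromethanesulfonate | CO/C=C(\OS(=O)(=O)C(F)(F)F)c1cc(OCc2ccccc2)c(OC)c(OCc2ccccc2)c1 | intermediate
15 | 1,3-bis(benzyloxy)-2-methoxy-5-(methoxyethynyl)benzene | COC#Cc1cc(OCc2ccccc2)c(OC)c(OCc2ccccc2)c1 | intermediate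
16 | 2-[3,5-bis(benzyloxy)-4-methoxyphenyl]-3,7,8-trimethoxy-5,6-[(diphenylmethylene)dioxy]-4H-chromen-4-one | COc1c(OCc2ccccc2)cc(-c2oc3c(OC)c(OC)c4OC(c5ccccc5)(c5ccccc5)Oc4c3c(=O)c2OC)cc1OCc1ccccc1 | intermediate
17 | 5,6,3',5'-tetrahydroxy-3,7,8,4'-tetramethoxyflavone | COc1c(O)cc(-c2oc3c(OC)c(OC)c(O)c(O)c3c(=O)c2OC)cc1O | target

**Step count and risk**
Total steps: 11. Longest linear sequence: 7 steps (8 → 9 → 10 → 12 → 14 → 15 → 16 → 17).

The three steps most likely to fail:

Step 10 (proposed new annulation). It may fail by acetolysis or hydration of the ynol ether, decarbonylation of the hindered acyl rhodium species, or the wrong insertion regiochemistry. The fallback uses known chemistry, sets out from 7 and 12 and comes back at 16. Phenol 7 is silylated (TBSCl, imidazole, DMF) to 5-[(tert-butyldimethylsilyl)oxy]-6,7-dimethoxy-2,2-diphenyl-1,3-benzodioxole-4-carbaldehyde F8. The lithium enolate of ketone 12 (LiHMDS, THF, −78 °C) adds to F8 in an aldol reaction to give 1-[3,5-bis(benzyloxy)-4-methoxyphenyl]-3-{5-[(tert-butyldimethylsilyl)oxy]-6,7-dimethoxy-2,2-diphenyl-1,3-benzodioxol-4-yl}-3-hydroxy-2-methoxypropan-1-one F9 as a diastereomer mixture. Dess–Martin oxidation gives the 2-methoxy-1,3-diketone 1-[3,5-bis(benzyloxy)-4-methoxyphenyl]-3-{5-[(tert-butyldimethylsilyl)oxy]-6,7-dimethoxy-2,2-diphenyl-1,3-benzodioxol-4-yl}-2-methoxypropane-1,3-dione F10. Desilylation (TBAF/AcOH, THF, 0 °C) followed by mild acid cyclodehydration (CSA cat., toluene, 4 Å MS, 60 °C), the classical β-diketone closure of flavones, gives 16.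

Step 3 (triol and ketal). Triol 4 is a hydroxyhydroquinone that oxidises in air and may char under the hot ketalisation. The fallback sets out from 3 and comes back at 7, so step 4 is skipped. Triacetate 3 is deacetylated and benzylated in one pot (K2CO3, BnBr, MeOH/acetone, reflux, Ar) to 1,2,4-tris(benzyloxy)-5,6-dimethoxybenzene F1. Vilsmeier–Haack formylation (POCl3, DMF, 70 °C) at the only free position gives 2,3,6-tris(benzyloxy)-4,5-dimethoxybenzaldehyde F2. Hydrogenolysis (H2, Pd/C, EtOAc, rt) gives 2,3,6-trihydroxy-4,5-dimethoxybenzaldehyde F3, in which the formyl group makes the hydroquinone far less oxidisable. Ph2CCl2 (Ph2O, 170 °C) then bridges the only catechol pair and gives 7.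

Step 9 (ynol ether formation). tert-Butoxide may attack sulfur of the triflate and return ketone 12, and 15 is acid-sensitive. The fallback sets out from 10 and comes back at 15 by the classical bromination and double dehydrobromination of an enol ether. DIBAL-H (THF, −78 °C) reduces Weinreb amide 10 to 3,5-bis(benzyloxy)-4-methoxybenzaldehyde F4. Wittig reaction with Ph3P=CHOMe (from the phosphonium chloride and KOt-Bu) gives 1,3-bis(benzyloxy)-2-methoxy-5-(2-methoxyethenyl)benzene F5 as an E/Z mixture. Br2 (CH2Cl2, −78 °C) gives 1,3-bis(benzyloxy)-5-(1,2-dibromo-2-methoxyethyl)-2-methoxybenzene F6, used crude. KOt-Bu removes one HBr to give 1,3-bis(benzyloxy)-5-(1-bromo-2-methoxyethenyl)-2-methoxybenzene F7, and a second equivalent (THF, −78 to 0 °C) gives 15.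

**Further compounds**
F1 | step 3 | 1,2,4-tris(benzyloxy)-5,6-dimethoxybenzene | COc1c(OC)c(OCc2ccccc2)cc(OCc2ccccc2)c1OCc1ccccc1
F2 | step 3 | 2,3,6-tris(benzyloxy)-4,5-dimethoxybenzaldehyde | COc1c(OC)c(OCc2ccccc2)c(C=O)c(OCc2ccccc2)c1OCc1ccccc1
F3 | step 3 | 2,3,6-trihydroxy-4,5-dimethoxybenzaldehyde | COc1c(OC)c(O)c(C=O)c(O)c1O
F4 | step 9 | 3,5-bis(benzyloxy)-4-methoxybenzaldehyde | COc1c(OCc2ccccc2)cc(C=O)cc1OCc1ccccc1
F5 | step 9 | 1,3-bis(benzyloxy)-2-methoxy-5-(2-methoxyethenyl)benzene (E/Z mixture) | COC=Cc1cc(OCc2ccccc2)c(OC)c(OCc2ccccc2)c1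
F6 | step 9 | 1,3-bis(benzyloxy)-5-(1,2-dibromo-2-methoxyethyl)-2-methoxybenzene (diastereomer mixture, racemic) | COC(Br)C(Br)c1cc(OCc2ccccc2)c(OC)c(OCc2ccccc2)c1
F7 | step 9 | 1,3-bis(benzyloxy)-5-(1-bromo-2-methoxyethenyl)-2-methoxybenzene (E/Z mixture) | COC=C(Br)c1cc(OCc2ccccc2)c(OC)c(OCc2ccccc2)c1
F8 | step 10 | 5-[(tert-butyldimethylsilyl)oxy]-6,7-dimethoxy-2,2-diphenyl-1,3-benzodioxole-4-carbaldehyde | COc1c(OC)c(O[Si](C)(C)C(C)(C)C)c(C=O)c2OC(c3ccccc3)(c3ccccc3)Oc12
F9 | step 10 | 1-[3,5-bis(benzyloxy)-4-methoxyphenyl]-3-{5-[(tert-butyldimethylsilyl)oxy]-6,7-dimethoxy-2,2-diphenyl-1,3-benzodioxol-4-yl}-3-hydroxy-2-methoxypropan-1-one (diastereomer mixture, racemic) | COC(C(O)c1c(O[Si](C)(C)C(C)(C)C)c(OC)c(OC)c2OC(c3ccccc3)(c3ccccc3)Oc12)C(=O)c1cc(OCc2ccccc2)c(OC)c(OCc2ccccc2)c1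
F10 | step 10 | 1-[3,5-bis(benzyloxy)-4-methoxyphenyl]-3-{5-[(tert-butyldimethylsilyl)oxy]-6,7-dimethoxy-2,2-diphenyl-1,3-benzodioxol-4-yl}-2-methoxypropane-1,3-dione (racemic) | COC(C(=O)c1c(O[Si](C)(C)C(C)(C)C)c(OC)c(OC)c2OC(c3ccccc3)(c3ccccc3)Oc12)C(=O)c1cc(OCc2ccccc2)c(OC)c(OCc2ccccc2)c1
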